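Retrosynthesis: after removal of the four phenol protecting groups, ring C is cut at C2–C3 (carbene C–H insertion); the diazo group is then taken off C3 (diazo transfer to an aryl methyl ketone), the ether bond O1–CH2 is cut (Williamson etherification), and the two aryl–prenyl bonds at C6 and C8 are cut last.
Forward: ring A is bought as 2,4,6-trihydroxyacetophenone and C-prenylated twice; ring B, from methyl 3,5-dihydroxybenzoate, is attached to O1 as a benzyl ether; ring C is the only ring that is built and is closed last, by the C2–C3 bond.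
Enabling feature: C2 is benzylic to ring B and bonded to O1, and it lies six atoms from C3 along C3–C4–C4a–C8a–O1–C2. A carbene at C3 therefore reaches its doubly activated C–H bonds through a six-membered transition state, while the fifth atom, O1, carries no hydrogen.
Stereochemistry: the single stereocentre C2 is set in the ring closure by the chiral catalyst Rh2(PTTL)4, which chooses between the two enantiotopic benzylic hydrogens; the two deprotections that follow are buffered or mildly acidic, so ring C is never opened.
Protecting groups: MOM on O7, O3' and O5'; triisopropylsilyl on O5, because a silyl ether survives the amide base used for the diazo transfer and offers the carbene neither a basic oxygen nor a C–H bond within reach.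

Key step: step 9

Notation: prenyl = 3-methylbut-2-en-1-yl, MOM = methoxymethyl, TIPS = triisopropylsilyl, PTTL = N-phthaloyl-tert-leucinate; flavanone numbering (O1, C2, C3, C4, C4a, C5 to C8, C8a, ring B C1' to C6') is used throughout.
Assumption: the Rh2(PTTL)4 enantiomer chosen is the one that replaces the benzylic hydrogen leading to the (2S) product; the sense of induction would be checked on a small scale.

Step 1
Reactants: 1 2,4,6-trihydroxyacetophenone; 2 prenyl bromide (1-bromo-3-methylbut-2-ene)
Product: 3 2,4,6-trihydroxy-3,5-diprenylacetophenone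
Conditions: 2 (2.2 equiv), aq. KOH (10%), 0 °C to rt
Reagents that add atoms: none
Why: In aqueous KOH the phloroglucinol-type phenoxide reacts as a carbon nucleophile (C-alkylation of an ambident phenolate) at its two free ring positions, water solvating the oxygens and so favouring C- over O-prenylation; the diprenyl ketone should be separable by chromatography from mono- and over-alkylated material.

Step 2
Reactants: 3 2,4,6-trihydroxy-3,5-diprenylacetophenone
Product: 4 2,6-dihydroxy-4-(MOM-oxy)-3,5-diprenylacetophenone
Conditions: MOMCl (1.05 equiv), K2CO3, acetone, 0 °C to rt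
Reagents that add atoms: chloromethyl methyl ether, COCCl
Why: The 4-hydroxyl, para to the acetyl group and not hydrogen-bonded to it, is the most acidic and should be etherified first in this Williamson-type alkylation, while the two chelated ortho hydroxyls stay free.

Step 3
Reactants: 5 methyl 3,5-dihydroxybenzoate
Product: 6 methyl 3,5-bis(MOM-oxy)benzoate
Conditions: MOMCl (2.5 equiv), K2CO3, acetone, 0 °C to rt
Reagents that add atoms: chloromethyl methyl ether, COCCl
Why: Williamson-type O-alkylation of both phenoxides with the reactive α-chloro ether should proceed cleanly, the ester being inert to carbonate.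

Step 4
Reactants: 6 methyl 3,5-bis(MOM-oxy)benzoate
Product: 7 3,5-bis(MOM-oxy)benzyl alcohol
Conditions: LiAlH4, THF, 0 °C
Reagents that add atoms: none
Why: Hydride reduction of the ester to the primary alcohol; MOM acetals are stable to LiAlH4.

Step 5
Reactants: 7 3,5-bis(MOM-oxy)benzyl alcohol
Product: 8 3,5-bis(MOM-oxy)benzyl bromide
Conditions: CBr4, PPh3, CH2Cl2, 0 °C
Reagents that add atoms: carbon tetrabromide, BrC(Br)(Br)Br
Why: The Appel reaction converts the benzylic alcohol into the bromide under essentially neutral conditions that the acid-labile MOM ethers tolerate.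

Step 6
Reactants: 4 2,6-dihydroxy-4-(MOM-oxy)-3,5-diprenylacetophenone; 8 3,5-bis(MOM-oxy)benzyl bromide
Product: 9 2-[3,5-bis(MOM-oxy)benzyloxy]-6-hydroxy-4-(MOM-oxy)-3,5-diprenylacetophenone
Conditions: 8 (1.05 equiv), K2CO3, DMF, rt
Reagents that add atoms: none
Why: Williamson etherification of one of the two equivalent ortho hydroxyls; the remaining hydroxyl, held in a strong hydrogen bond to the carbonyl and now more hindered, should not react, so the mono-ether with the O1–CH2 bond in place is expected.

Step 7
Reactants: 9 2-[3,5-bis(MOM-oxy)benzyloxy]-6-hydroxy-4-(MOM-oxy)-3,5-diprenylacetophenone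
Product: 10 2-[3,5-bis(MOM-oxy)benzyloxy]-4-(MOM-oxy)-3,5-diprenyl-6-(TIPS-oxy)acetophenone
Conditions: NaH (1.05 equiv), THF, 0 °C; TIPSCl, 0 °C to rt
Reagents that add atoms: chlorotriisopropylsilane, CC(C)[Si](Cl)(C(C)C)C(C)C
Why: O-silylation of the sodium phenoxide (one equivalent of base leaves the far less acidic methyl ketone alone) masks the last hydroxyl as a bulky silyl ether which, unlike an ester, cannot transfer to the enolate in step 8 (no Baker–Venkataraman-type acyl shift) and, unlike a free phenol, cannot trap the carbene in step 9.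

Step 8
Reactants: 10 2-[3,5-bis(MOM-oxy)benzyloxy]-4-(MOM-oxy)-3,5-diprenyl-6-(TIPS-oxy)acetophenone
Product: 12 2-diazo-1-{2-[3,5-bis(MOM-oxy)benzyloxy]-4-(MOM-oxy)-3,5-diprenyl-6-(TIPS-oxy)phenyl}ethanone, via trifluoroacetyl ketone 11 (not isolated)
Conditions: LiN(SiMe3)2, THF, −78 °C; CF3CO2CH2CF3, −78 °C; aq. NH4Cl work-up; then MsN3, Et3N, H2O, MeCN, rt
Reagents that add atoms: 2,2,2-trifluoroethyl trifluoroacetate, O=C(OCC(F)(F)F)C(F)(F)F; methanesulfonyl azide, CS(=O)(=O)N=[N+]=[N-]
Why: In this detrifluoroacetylative diazo transfer the kinetic lithium enolate of the methyl ketone is C-acylated by the trifluoroacetate (Claisen-type acylation), and the strongly acidic 1,3-diketone 11 then accepts the diazo group from MsN3 under Et3N (Regitz diazo transfer) and loses its trifluoroacetyl group to water, leaving the diazomethyl ketone; silyl ether, MOM acetals, benzyl ether and prenyl groups are inert to these conditions.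

Step 9
Reactants: 12 2-diazo-1-{2-[3,5-bis(MOM-oxy)benzyloxy]-4-(MOM-oxy)-3,5-diprenyl-6-(TIPS-oxy)phenyl}ethanone
Product: 13 (2S)-2-[3,5-bis(MOM-oxy)phenyl]-7-(MOM-oxy)-6,8-diprenyl-5-(TIPS-oxy)chroman-4-one
Conditions: Rh2(PTTL)4 (2 mol %, enantiomer giving the 2S configuration), CH2Cl2, 0 °C, slow addition of 12
Reagents that add atoms: none
Why: The divalent rhodium dimer Rh2(PTTL)4 binds the diazo carbon of 12, N2 leaves, and the electrophilic catalyst-bound carbene at C3 inserts in a concerted three-centre step with hydride-transfer character into one benzylic O–CH2 hydrogen, forming C2–C3 and releasing the catalyst. The closest known reaction type is the dirhodium carboxylate catalysed intramolecular C–H insertion of 2-alkoxyaryl diazomethyl ketones to chroman-4-ones. Ring C closes as a 1,6-insertion through a six-membered transition state made of C3, C4, C4a, C8a, O1 and C2; a 1,5-insertion is excluded because the fifth atom is O1. C2 is set by the catalyst alone, the phthalimido walls of the four tert-leucinate ligands differentiating the two enantiotopic hydrogens of the O–CH2 group, and it is not epimerisable afterwards under the non-basic conditions used. The step needs insertion to outrun attack of the O1 lone pair on the carbene (five-membered oxonium ylide, then 1,2-benzyl shift to a benzofuranone); what should secure this is the double activation of the C–H bonds (benzylic and next to oxygen), the C8 prenyl group beside O1, which turns the O–CH2 group toward the carbene, and a carboxylate catalyst of moderate electrophilicity in a non-coordinating solvent at low temperature. The other groups should stay out of the reaction: the O5 silyl ether is bulky, weakly basic and has no C–H bond within reach, both prenyl groups sit meta to the carbon bearing the diazoacetyl group and cannot reach the carbene, and the MOM groups are remote.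

Step 10
Reactants: 13 (2S)-2-[3,5-bis(MOM-oxy)phenyl]-7-(MOM-oxy)-6,8-diprenyl-5-(TIPS-oxy)chroman-4-one
Product: 14 (2S)-2-[3,5-bis(MOM-oxy)phenyl]-5-hydroxy-7-(MOM-oxy)-6,8-diprenylchroman-4-one
Conditions: Bu4NF, AcOH (1:1), THF, 0 °C
Reagents that add atoms: none
Why: Fluoride cleaves the aryl Si–O bond (desilylation driven by the Si–F bond) while acetic acid buffers the phenoxide released, so no base strong enough to open ring C by retro-oxa-Michael elimination and racemise C2 is present; MOM ethers and alkenes are untouched.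

Step 11
Reactants: 14 (2S)-2-[3,5-bis(MOM-oxy)phenyl]-5-hydroxy-7-(MOM-oxy)-6,8-diprenylchroman-4-one
Product: 15 (2S)-2-(3,5-dihydroxyphenyl)-5,7-dihydroxy-6,8-diprenylchroman-4-one
Conditions: HCl (1 M in MeOH), rt
Reagents that add atoms: none
Why: Acid-catalysed transacetalisation with methanol removes the three aryl MOM ethers as dimethoxymethane, the usual way of unmasking prenylated flavanones; at room temperature the C2–O1 bond and the prenyl double bonds should be left alone.

Compound list
1 | 2,4,6-trihydroxyacetophenone | CC(=O)c1c(O)cc(O)cc1O | starting material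
2 | prenyl bromide (1-bromo-3-methylbut-2-ene) | CC(C)=CCBr | starting material
3 | 2,4,6-trihydroxy-3,5-bis(3-methylbut-2-enyl)acetophenone | CC(=O)c1c(O)c(CC=C(C)C)c(O)c(CC=C(C)C)c1O | intermediate
4 | 2,6-dihydroxy-4-(methoxymethoxy)-3,5-bis(3-methylbut-2-enyl)acetophenone | CC(=O)c1c(O)c(CC=C(C)C)c(OCOC)c(CC=C(C)C)c1O | intermediate
5 | methyl 3,5-dihydroxybenzoate | COC(=O)c1cc(O)cc(O)c1 | starting material
6 | methyl 3,5-bis(methoxymethoxy)benzoate | COCOc1cc(OCOC)cc(C(=O)OC)c1 | intermediate
7 | 3,5-bis(methoxymethoxy)benzyl alcohol | COCOc1cc(CO)cc(OCOC)c1 | intermediate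
8 | 3,5-bis(methoxymethoxy)benzyl bromide | COCOc1cc(CBr)cc(OCOC)c1 | intermediate
9 | 2-[3,5-bis(methoxymethoxy)benzyloxy]-6-hydroxy-4-(methoxymethoxy)-3,5-bis(3-methylbut-2-enyl)acetophenone | CC(=O)c1c(O)c(CC=C(C)C)c(OCOC)c(CC=C(C)C)c1OCc1cc(OCOC)cc(OCOC)c1 | intermediate
10 | 2-[3,5-bis(methoxymethoxy)benzyloxy]-4-(methoxymethoxy)-3,5-bis(3-methylbut-2-enyl)-6-(triisopropylsilyloxy)acetophenone | CC(=O)c1c(O[Si](C(C)C)(C(C)C)C(C)C)c(CC=C(C)C)c(OCOC)c(CC=C(C)C)c1OCc1cc(OCOC)cc(OCOC)c1 | intermediate
11 | 4,4,4-trifluoro-1-{2-[3,5-bis(methoxymethoxy)benzyloxy]-4-(methoxymethoxy)-3,5-bis(3-methylbut-2-enyl)-6-(triisopropylsilyloxy)phenyl}butane-1,3-dione | O=C(CC(=O)C(F)(F)F)c1c(O[Si](C(C)C)(C(C)C)C(C)C)c(CC=C(C)C)c(OCOC)c(CC=C(C)C)c1OCc1cc(OCOC)cc(OCOC)c1 | intermediate (not isolated)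
12 | 2-diazo-1-{2-[3,5-bis(methoxymethoxy)benzyloxy]-4-(methoxymethoxy)-3,5-bis(3-methylbut-2-enyl)-6-(triisopropylsilyloxy)phenyl}ethanone | [N-]=[N+]=CC(=O)c1c(O[Si](C(C)C)(C(C)C)C(C)C)c(CC=C(C)C)c(OCOC)c(CC=C(C)C)c1OCc1cc(OCOC)cc(OCOC)c1 | intermediate
13 | (2S)-2-[3,5-bis(methoxymethoxy)phenyl]-7-(methoxymethoxy)-6,8-bis(3-methylbut-2-enyl)-5-(triisopropylsilyloxy)chroman-4-one | CC(C)=CCc1c(OCOC)c(CC=C(C)C)c2c(c1O[Si](C(C)C)(C(C)C)C(C)C)C(=O)C[C@@H](c1cc(OCOC)cc(OCOC)c1)O2 | intermediate
14 | (2S)-2-[3,5-bis(methoxymethoxy)phenyl]-5-hydroxy-7-(methoxymethoxy)-6,8-bis(3-methylbut-2-enyl)chroman-4-one | CC(C)=CCc1c(OCOC)c(CC=C(C)C)c2c(c1O)C(=O)C[C@@H](c1cc(OCOC)cc(OCOC)c1)O2 | intermediate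
15 | (2S)-2-(3,5-dihydroxyphenyl)-5,7-dihydroxy-6,8-bis(3-methylbut-2-enyl)chroman-4-one | CC(C)=CCc1c(O)c(CC=C(C)C)c2c(c1O)C(=O)C[C@@H](c1cc(O)cc(O)c1)O2 | target

Total step count: 11.
Longest linear sequence: 9 steps (5 to 15 through steps 3, 4, 5, 6, 7, 8, 9, 10 and 11); the ring A line from 1 needs 8.

Steps most likely to fail

Step 9. The carbene may be captured by the lone pair of O1 (oxonium ylide, then migration of the benzyl group from oxygen to carbon), or the acceptor-only carbene may discriminate poorly between the two enantiotopic hydrogens. In that case ring C would be closed at O1–C2 instead and the enantiomer secured by kinetic resolution. The fallback leaves the route at 4 and 7 and rejoins it at 15. MnO2 in CH2Cl2 should oxidise 7 to 3,5-bis(methoxymethoxy)benzaldehyde F1. A second MOM group (MOMCl, iPr2NEt, CH2Cl2) should turn 4 into 2-hydroxy-4,6-bis(methoxymethoxy)-3,5-diprenylacetophenone F2. Claisen–Schmidt condensation of the two (KOH, EtOH/H2O, rt) should give the 2'-hydroxychalcone F3, which NaOAc in refluxing EtOH should close by intramolecular oxa-Michael addition to the racemic tetra-MOM flavanone F4. Asymmetric transfer hydrogenation with RuCl(p-cymene)(TsDPEN) and HCO2H/Et3N, stopped near half conversion, would then resolve F4. The catalyst enantiomer that reduces the (2R)-ketone faster is used, to be identified on F4. The resolution should leave the (2S)-tetra-MOM flavanone F5 and convert its antipode into the (2R,4R)-cis-flavan-4-ol F6, which is separated. Methanolic HCl as in step 11 would then remove the four MOM groups of F5 to give 15.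

Step 8. The silyl group may migrate from O5 to the enolate oxygen, or C-acylation of the hindered, doubly ortho-substituted lithium enolate may be incomplete. The strong base would then be avoided altogether; the fallback runs from 10 to 12. Heating 10 with Me2NCH(OMe)2 in toluene at 100 °C should give the (E)-3-(dimethylamino)-1-arylprop-2-en-1-one (enaminone) F7. Treatment of it with TsN3 in MeCN at rt should deliver 12: the azide adds across the enamine double bond and the triazoline fragments, expelling the N-sulfonyl formamidine.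

Step 11. Brønsted acid may add the freed C5 or C7 hydroxyl (or methanol) across a neighbouring prenyl double bond, closing a dimethylchroman ring before the last MOM group has left. The acetals would then be exchanged under buffered, non-protic conditions; the fallback runs from 13 to 15 and replaces steps 10 and 11. Me3SiOTf with 2,2'-bipyridyl in MeCN at 0 °C should convert the three aryl MOM ethers of 13 into trimethylsilyl ethers, giving the 5-O-triisopropylsilyl-7,3',5'-tris-O-trimethylsilyl flavanone F8. Bu4NF/AcOH in THF would then remove all four silyl groups to give 15.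

Further compounds
F1 | step 9 | 3,5-bis(methoxymethoxy)benzaldehyde | COCOc1cc(C=O)cc(OCOC)c1
F2 | step 9 | 2-hydroxy-4,6-bis(methoxymethoxy)-3,5-bis(3-methylbut-2-enyl)acetophenone | CC(=O)c1c(O)c(CC=C(C)C)c(OCOC)c(CC=C(C)C)c1OCOC
F3 | step 9 | (E)-1-[2-hydroxy-4,6-bis(methoxymethoxy)-3,5-bis(3-methylbut-2-enyl)phenyl]-3-[3,5-bis(methoxymethoxy)phenyl]prop-2-en-1-one | COCOc1cc(/C=C/C(=O)c2c(O)c(CC=C(C)C)c(OCOC)c(CC=C(C)C)c2OCOC)cc(OCOC)c1
F4 | step 9 | racemic 2-[3,5-bis(methoxymethoxy)phenyl]-5,7-bis(methoxymethoxy)-6,8-bis(3-methylbut-2-enyl)chroman-4-one | CC(C)=CCc1c(OCOC)c(CC=C(C)C)c2c(c1OCOC)C(=O)CC(c1cc(OCOC)cc(OCOC)c1)O2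
F5 | step 9 | (2S)-2-[3,5-bis(methoxymethoxy)phenyl]-5,7-bis(methoxymethoxy)-6,8-bis(3-methylbut-2-enyl)chroman-4-one | CC(C)=CCc1c(OCOC)c(CC=C(C)C)c2c(c1OCOC)C(=O)C[C@@H](c1cc(OCOC)cc(OCOC)c1)O2
F6 | step 9 | (2R,4R)-2-[3,5-bis(methoxymethoxy)phenyl]-5,7-bis(methoxymethoxy)-6,8-bis(3-methylbut-2-enyl)chroman-4-ol (cis) | CC(C)=CCc1c(OCOC)c(CC=C(C)C)c2c(c1OCOC)[C@H](O)C[C@H](c1cc(OCOC)cc(OCOC)c1)O2
F7 | step 8 | (E)-3-(dimethylamino)-1-{2-[3,5-bis(methoxymethoxy)benzyloxy]-4-(methoxymethoxy)-3,5-bis(3-methylbut-2-enyl)-6-(triisopropylsilyloxy)phenyl}prop-2-en-1-one | CN(C)/C=C/C(=O)c1c(O[Si](C(C)C)(C(C)C)C(C)C)c(CC=C(C)C)c(OCOC)c(CC=C(C)C)c1OCc1cc(OCOC)cc(OCOC)c1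
F8 | step 11 | (2S)-2-[3,5-bis(trimethylsilyloxy)phenyl]-6,8-bis(3-methylbut-2-enyl)-5-(triisopropylsilyloxy)-7-(trimethylsilyloxy)chroman-4-one | CC(C)=CCc1c(O[Si](C)(C)C)c(CC=C(C)C)c2c(c1O[Si](C(C)C)(C(C)C)C(C)C)C(=O)C[C@@H](c1cc(O[Si](C)(C)C)cc(O[Si](C)(C)C)c1)O2
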